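**Retrosynthetic overview**
1. Both pyridine rings come off last: double hydroboration / B-alkyl Suzuki coupling of a bis(terminal alkene) isoxazolidine with two molecules of 3-bromopyridine, one per chain end.
2. The isoxazolidine ring (N–O–C3) comes from convex-face hydride reduction of a cis-fused bicyclic hemiketal; this sets C3.
3. The hemiketal comes from a cis β-amino ketone by N-oxygenation; the ketone comes from organolithium opening of an N-alkyl cis-fused β-lactam.
4. The β-lactam (C3–C3a bond, C3a and C6a) comes from a photochemical 1,3-carbamoyl shift of (−)-Vince lactam, then hydrogenation.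
5. Ring order: cyclopentane bought in 1, four-membered lactam ring made with light and opened again, isoxazolidine ring closed last.

Assumption: the target SMILES is read as (3S,3aS,6aR), with H3, H3a and H6a all on one face; compounds 1, 4, 6 and 13 are bought.

**Step 1**
Reactants: 1 (1R,4S)-2-azabicyclo[2.2.1]hept-5-en-3-one ((−)-Vince lactam)
Product: 2 (1S,5R)-6-azabicyclo[3.2.0]hept-2-en-7-one
Conditions: hν 254 nm (low-pressure Hg lamp, quartz), degassed MeCN, 0.02 M, −20 °C, to about half conversion; 1 recovered and recycled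
Reagents that add atoms: none
Why: Proposed new method: direct n→π* excitation of the lactam carbonyl should break the strained allylic C3–C4 bond (alpha-cleavage, Norrish type 1); the carbamoyl carbon stays tied through N2 to C1, does not lose CO, and re-bonds at the far allyl terminus C6 on the face that carries nitrogen, which closes the four-membered ring cis and passes the bought C1 configuration on to the new C–C stereocenter while C1 itself is untouched; the closest known reaction type is the photochemical 1,3-acyl shift of β,γ-unsaturated ketones on direct irradiation (bicyclo[2.2.1]hept-5-en-2-one to bicyclo[3.2.0]hept-2-en-7-one), not yet shown for a lactam.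

**Step 2**
Reactants: 2 (1S,5R)-6-azabicyclo[3.2.0]hept-2-en-7-one
Product: 3 (1S,5R)-6-azabicyclo[3.2.0]heptan-7-one
Conditions: H2 (1 atm), 10% Pd/C, EtOAc, rt
Reagents that add atoms: none
Why: Heterogeneous catalytic hydrogenation saturates the ring alkene; no stereocenter forms and the cis fusion is locked by the four-membered ring.

**Step 3**
Reactants: 3 (1S,5R)-6-azabicyclo[3.2.0]heptan-7-one; 4 12-bromododec-1-ene
Product: 5 (1S,5R)-6-(dodec-11-en-1-yl)-6-azabicyclo[3.2.0]heptan-7-one
Conditions: NaH (1.1 equiv), DMF, 0 °C; then 4 (1.1 equiv), rt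
Reagents that add atoms: none
Why: N-alkylation of the deprotonated lactam nitrogen by SN2 displacement of a primary bromide; no carbon stereocenter is involved.

**Step 4**
Reactants: 5 (1S,5R)-6-(dodec-11-en-1-yl)-6-azabicyclo[3.2.0]heptan-7-one; 6 8-bromooct-1-ene
Product: 9 1-[(1S,2R)-2-(dodec-11-en-1-ylamino)cyclopentyl]non-8-en-1-one, via oct-7-enyllithium 7 (not isolated), via lithium hemiaminal alkoxide 8 (not isolated)
Conditions: 6, Li (1% Na, 2.2 equiv), Et2O, −10 °C; added to 5, THF, −78 °C, 1 h; AcOH (1.1 equiv), −78 °C, then H2O, cold work-up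
Reagents that add atoms: none
Why: Nucleophilic acyl substitution on a strained tertiary amide: 7 adds once to the β-lactam carbonyl, the tetrahedral alkoxide 8 holds at −78 °C so no second addition occurs, and on protonation 8 opens by C–N cleavage (strain release) to the β-amino ketone with both ring stereocenters untouched.

**Step 5**
Reactants: 9 1-[(1S,2R)-2-(dodec-11-en-1-ylamino)cyclopentyl]non-8-en-1-one
Product: 10 1-[(1S,2R)-2-[(benzoyloxy)(dodec-11-en-1-yl)amino]cyclopentyl]non-8-en-1-one
Conditions: (PhCO2)2 (1.2 equiv), K2HPO4 (1.5 equiv), DMF, rt, 12 h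
Reagents that add atoms: dibenzoyl peroxide, O=C(OOC(=O)c1ccccc1)c1ccccc1
Why: Electrophilic N-oxygenation: the secondary amine attacks the peroxide O–O bond (SN2 at oxygen) and stops at the O-benzoyl hydroxylamine, so no nitrone forms; alkenes, ketone and stereocenters are not touched.

**Step 6**
Reactants: 10 1-[(1S,2R)-2-[(benzoyloxy)(dodec-11-en-1-yl)amino]cyclopentyl]non-8-en-1-one
Product: 12 (3S,3aS,6aR)-1-(dodec-11-en-1-yl)-3-(oct-7-en-1-yl)hexahydro-1H-cyclopenta[c]isoxazole, via bicyclic hemiketal 11 (not isolated)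
Conditions: K2CO3 (0.2 equiv), MeOH, 0 °C, 1 h; evaporate; Et3SiH (5 equiv), BF3·OEt2 (3 equiv, Lewis acid promoter), CH2Cl2, −78 → −20 °C
Reagents that add atoms: none
Why: Catalytic methanolysis frees the N–OH group, which adds to the ketone (5-exo-trig) to give the cis-fused hemiketal 11; Lewis-acid ionization of its C3–OH and hydride transfer from Et3SiH to the convex face of the bicycle (anti to the C3a–C4 bond) sets C3 as S with H3 cis to H3a and H6a (Kishi-type lactol reduction, ionic hydrogenation).

**Step 7**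
Reactants: 12 (3S,3aS,6aR)-1-(dodec-11-en-1-yl)-3-(oct-7-en-1-yl)hexahydro-1H-cyclopenta[c]isoxazole; 13 3-bromopyridine
Product: 15 (3S,3aS,6aR)-1-[12-(pyridin-3-yl)dodecyl]-3-[8-(pyridin-3-yl)octyl]hexahydro-1H-cyclopenta[c]isoxazole, via bis(9-BBN) alkylborane 14 (not isolated)
Conditions: 9-BBN (2.6 equiv), THF, 0 °C → rt; then 13 (2.6 equiv in all, two molecules consumed), [1,1'-bis(diphenylphosphino)ferrocene]palladium dichloride PdCl2(dppf) (8 mol %), 3 M aq K3PO4, DMF, 60 °C
Reagents that add atoms: 3-bromopyridine (second equivalent), Brc1cccnc1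
Why: Anti-Markovnikov hydroboration of both terminal alkenes gives bis-borane 14, and each of its two primary C–B bonds then undergoes B-alkyl Suzuki–Miyaura coupling with one molecule of the heteroaryl bromide, so two molecules of 3-bromopyridine are taken up; the N–O bond and the three stereocenters are spectators.

**Compound list**
1 | (1R,4S)-2-azabicyclo[2.2.1]hept-5-en-3-one | O=C1N[C@@H]2C[C@H]1C=C2 | starting material
2 | (1S,5R)-6-azabicyclo[3.2.0]hept-2-en-7-one | O=C1N[C@@H]2CC=C[C@H]12 | intermediate
3 | (1S,5R)-6-azabicyclo[3.2.0]heptan-7-one | O=C1N[C@@H]2CCC[C@H]12 | intermediate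
4 | 12-bromododec-1-ene | C=CCCCCCCCCCCBr | starting material
5 | (1S,5R)-6-(dodec-11-en-1-yl)-6-azabicyclo[3.2.0]heptan-7-one | O=C1N(CCCCCCCCCCC=C)[C@@H]2CCC[C@H]12 | intermediate
6 | 8-bromooct-1-ene | C=CCCCCCCBr | starting material
7 | oct-7-en-1-yllithium | [Li]CCCCCCC=C | intermediate (not isolated)
8 | lithium (1S,5R)-6-(dodec-11-en-1-yl)-7-(oct-7-en-1-yl)-6-azabicyclo[3.2.0]heptan-7-olate (C7 unassigned) | [Li+].[O-]C1(CCCCCCC=C)N(CCCCCCCCCCC=C)[C@@H]2CCC[C@H]12 | intermediate (not isolated)
9 | 1-[(1S,2R)-2-(dodec-11-en-1-ylamino)cyclopentyl]non-8-en-1-one | C=CCCCCCCC(=O)[C@H]1CCC[C@H]1NCCCCCCCCCCC=C | intermediate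
10 | 1-[(1S,2R)-2-[(benzoyloxy)(dodec-11-en-1-yl)amino]cyclopentyl]non-8-en-1-one | C=CCCCCCCC(=O)[C@H]1CCC[C@H]1N(CCCCCCCCCCC=C)OC(=O)c1ccccc1 | intermediate
11 | (3aS,6aR)-1-(dodec-11-en-1-yl)-3-(oct-7-en-1-yl)hexahydro-1H-cyclopenta[c]isoxazol-3-ol (C3 epimers) | C=CCCCCCCCCCCN1OC(O)(CCCCCCC=C)[C@H]2CCC[C@H]21 | intermediate (not isolated)
12 | (3S,3aS,6aR)-1-(dodec-11-en-1-yl)-3-(oct-7-en-1-yl)hexahydro-1H-cyclopenta[c]isoxazole | C=CCCCCCCCCCCN1O[C@@H](CCCCCCC=C)[C@H]2CCC[C@H]21 | intermediate
13 | 3-bromopyridine | Brc1cccnc1 | starting material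
14 | (3S,3aS,6aR)-1-[12-(9-borabicyclo[3.3.1]nonan-9-yl)dodecyl]-3-[8-(9-borabicyclo[3.3.1]nonan-9-yl)octyl]hexahydro-1H-cyclopenta[c]isoxazole | C1CC2CCCC(C1)B2CCCCCCCCCCCCN1O[C@@H](CCCCCCCCB2C3CCCC2CCC3)[C@H]2CCC[C@H]21 | intermediate (not isolated)
15 | (3S,3aS,6aR)-1-[12-(pyridin-3-yl)dodecyl]-3-[8-(pyridin-3-yl)octyl]hexahydro-1H-cyclopenta[c]isoxazole | c1cncc(CCCCCCCCCCCCN2O[C@@H](CCCCCCCCc3cccnc3)[C@H]3CCC[C@H]32)c1 | target

**Step count and risks**
Total steps: 7. Longest linear sequence: 7 (1 → 15).

Step 1 (the new photochemical shift) is the most likely to fail. The lactam absorbs only weakly at 254 nm, product 2 is itself a β,γ-unsaturated lactam so a photostationary mixture is expected, and the same bond cleavage can instead fragment to cyclopentadiene and isocyanic acid. The fallback uses known chemistry, sets out from compound 4 and comes back at compound 5. Bought ethyl (1S,2R)-2-aminocyclopentane-1-carboxylate F1, used in excess, is mono-N-alkylated with 4 (K2CO3, MeCN, 60 °C) to give ethyl (1S,2R)-2-(dodec-11-en-1-ylamino)cyclopentane-1-carboxylate F2. t-BuMgCl (THF, 0 °C) then closes F2 to the β-lactam 5, a Grignard-mediated lactamization of a β-amino ester. Both ring stereocenters are then bought directly and steps 1–3 fall away.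

Step 4 may suffer from a second addition of 7, from enolization of the lactam, or from epimerization and retro-Michael loss of the amine in 9 during work-up. The fallback sets out from compound 5 and comes back at compound 9. Acidic methanolysis of 5 (HCl, MeOH, 50 °C) gives methyl (1S,2R)-2-(dodec-11-en-1-ylamino)cyclopentane-1-carboxylate F3. MeNH(OMe)·HCl with i-PrMgCl (THF, −20 °C) turns F3 into (1S,2R)-2-(dodec-11-en-1-ylamino)-N-methoxy-N-methylcyclopentane-1-carboxamide F4. The chelated Weinreb amide F4 takes up exactly one equivalent of 7 (2.2 equiv used because of the N–H, THF, −78 °C) to give 9.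

Step 6 has three weak points: base-induced retro-aza-Michael of the freed hydroxylamine (loss of enantiopurity at C6a), slow ionization if the Lewis acid sits on nitrogen, and an untested facial ratio in the hydride transfer. The fallback sets out from compound 10 and comes back at compound 12. After the same methanolysis to 11, NaBH4 (MeOH, −20 °C) reduces the open-chain ketone tautomer. The carbinol epimers are separated to give (1R)-1-[(1S,2R)-2-[dodec-11-en-1-yl(hydroxy)amino]cyclopentyl]non-8-en-1-ol F5. An intramolecular Mitsunobu reaction of F5 (PPh3, DIAD, THF, 0 °C) closes the ring by SN2 attack of the N–OH oxygen with inversion, giving (3S)-configured 12. Which epimer NaBH4 favours is not predictable here.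

**Further compounds**
F1 | step 1 | ethyl (1S,2R)-2-aminocyclopentane-1-carboxylate | CCOC(=O)[C@H]1CCC[C@H]1N
F2 | step 1 | ethyl (1S,2R)-2-(dodec-11-en-1-ylamino)cyclopentane-1-carboxylate | CCOC(=O)[C@H]1CCC[C@H]1NCCCCCCCCCCC=C
F3 | step 4 | methyl (1S,2R)-2-(dodec-11-en-1-ylamino)cyclopentane-1-carboxylate | COC(=O)[C@H]1CCC[C@H]1NCCCCCCCCCCC=C
F4 | step 4 | (1S,2R)-2-(dodec-11-en-1-ylamino)-N-methoxy-N-methylcyclopentane-1-carboxamide | CON(C)C(=O)[C@H]1CCC[C@H]1NCCCCCCCCCCC=C
F5 | step 6 | (1R)-1-[(1S,2R)-2-[dodec-11-en-1-yl(hydroxy)amino]cyclopentyl]non-8-en-1-ol | O[C@H](CCCCCCC=C)[C@H]1CCC[C@H]1N(O)CCCCCCCCCCC=C
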